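Slowness was the first thing I read. At 15.0 s birch held 2.8% of first product and oak 2.9%, with none of the gas in solution at the start. Birch and oak looked nearly the same, with equal temperature and gas, but by 80.0 s birch read a higher percent, 30.3% against 23.8% in oak.

| setting | birch | larch | oak | amber | green | teal | grey |
|---|---|---|---|---|---|---|---|
| substrate | 0.26 M | 0.37 M | 0.43 M | 0.50 M | 0.25 M | 0.50 M | 0.25 M |
| gas | 200 mM (held) | 200 mM (held) | 200 mM (held) | 200 mM (held) | 200 mM (held) | 200 mM (held) | 200 mM (held) |
| temperature | 70 °C | 92 °C | 70 °C | 60 °C | 60 °C | 100 °C | 100 °C |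
| remark | run made earlier | run made earlier | run made earlier |  |  |  |  |
| time |  |  |  | 4.0 min | 4.0 min | 4.0 min | 4.0 min |

| run | time / s | first product / % |
|---|---|---|
| birch | 15.0 | 2.8 |
| birch | 30.0 | 6.9 |
| birch | 50.0 | 16.0 |
| birch | 60.0 | 19.3 |
| birch | 80.0 | 30.3 |
| larch | 10.0 | 3.1 |
| larch | 15.0 | 6.2 |
| larch | 20.0 | 6.5 |
| larch | 25.0 | 12.9 |
| oak | 15.0 | 2.9 |
| oak | 30.0 | 6.4 |
| oak | 50.0 | 13.2 |
| oak | 60.0 | 17.8 |
| oak | 80.0 | 23.8 |

(each reading ± 1 percentage point)

- at the start none of the gas is in solution

1. ranking by amount of first product, in percent of the substrate charged, from high to low, at 4.0 min (amber / green / teal / grey)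
2. the amount of first product, in percent of the substrate charged of the flask you put first, at 4.0 min
3. the amount of first product, in percent of the substrate charged of the flask you put last, at 4.0 min

I took the symmetric case as the zero of a scale. A flask whose rate is proportional to substrate converts the same percent at any charge, provided the gas level and time are the same. That is zero. At the other end, a flask held to a fixed gas supply, the mass-transfer limit, makes the same moles per litre at any charge while its substrate lasts, and that is one. Oak lay between: at 80.0 s it had made 0.102 M against 0.0788 M in birch, more moles but a lower percent.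

I summed the readings from 50.0 s to 80.0 s in each run to damp the scatter of 1 percentage point. The charge index, the logarithm of the dilute-to-concentrated percent ratio divided by the logarithm of the concentrated-to-dilute charge ratio, read 0.358. This was a reading at 70 °C, from the first 80.0 s of two runs. Carried over unchanged as my own estimate, it put green above amber and grey above teal, each by a factor of 1.28. That gave me a ratio, not a level.

The forecast gave grey > teal > green > amber, with 99% on top and 50% at the bottom, and said “I assume no detectable loss of first product”. On the order within each pair, my reckoning and the forecast agreed.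

The flasks gave teal > grey > green > amber, with teal at 84.3% and amber at 55.5%.

    partner + first product → bis adduct (k = 6.25 × 10⁻⁴ L mol⁻¹ s⁻¹, Ea = 83.0 kJ mol⁻¹)
    partner + bis adduct → triple product (k = 0.0762 L mol⁻¹ s⁻¹, Ea = 46.0 kJ mol⁻¹)
    partner ⇌ dormant form (K = 0.985, k = 6.73 × 10⁻⁴ s⁻¹, Ea = 106 kJ mol⁻¹, ΔH = 7.00 kJ mol⁻¹)
    gas ⇌ partner, rate k4*(csat - [partner]) (kL = 0.0217 s⁻¹)
    substrate + partner → first product (k = 0.0299 L mol⁻¹ s⁻¹, Ea = 58.0 kJ mol⁻¹)
    (constants at 60 °C)

At 60 °C the index from green and amber was 0.137. At 100 °C, grey and teal gave −0.106, below the zero of the scale, and at 4.00 min grey held 18.5% of triple product against 9.45% in teal. For amber charged with 2.0 M of substrate, the index from birch and oak scaled amber's percent down to 33.8%. That flask gave 33.2% of first product, with 66.7% of its substrate still there.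

The data stem from a simulated flask for an exercise, noise included.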